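(The data were computed for substances that don't exist; the scatter is artificial.)

The ratio I hand over with the green flask stands at 0.101: left-handed product per side product, a selectivity summed over the readings from 5.00 min to 20.0 min.

- green: left-handed substrate 0.40 M; right-handed substrate 0.40 M; coupling partner 3 equiv; the very flask that is asked about, followed so far
- flask: left-handed substrate 0.40 M; coupling partner 3.00 equiv; right-handed substrate 0.40 M; time 3.0 h

green run (percent of the left-handed substrate and right-handed substrate together charged)

| time / min | left-handed substrate / % | left-handed product / % | side product / % |
|---|---|---|---|
| 2.00 | 8 | 12 | 47 |
| 5.00 | 2 | 5 | 82 |
| 10.0 | 2 | 9 | 83 |
| 15.0 | 1 | 9 | 86 |
| 20.0 | 0 | 11 | 87 |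

(scatter of a reading: 2 percentage points)

- coupling partner is single-handed; left-handed substrate and right-handed substrate are mirror images of each other, charged as a racemate, each of them at the stated concentration
- what may be going on: coupling partner + left-handed substrate -> left-handed product; coupling partner + right-handed substrate -> right-handed product; left-handed substrate <-> achiral form; right-handed substrate <-> achiral form; achiral form -> waste; achiral form -> side product; 2 coupling partner -> self-condensation product
- the reaction counts as stopped when no species that holds the left-handed substrate and right-handed substrate together changes by six tenths of a point or more over the second half of the time
- the handed part of coupling partner does not stay in what it makes, so the products of the two hands are mirror images too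
- what has gone into achiral form counts as reacted

1. which holds at 3.0 h: what has brought the reaction to rest, or that it has not come to rest (all of the left-handed substrate has reacted / it is still moving / forward and back rates have come level)
2. conversion of left-handed substrate and right-handed substrate together at 3.0 h
3. amount of left-handed product at 3.0 h, in percent of the left-handed substrate and right-handed substrate together charged
4. amount of side product at 3.0 h, in percent of the left-handed substrate and right-handed substrate together charged

To whoever takes over the green flask: at any moment left-handed product grows with c(coupling partner) times c(left-handed substrate), and side product grows with c(achiral form), so while substrate and achiral form keep their proportion, the comparison of the two rates follows c(coupling partner) and drifts down as that falls. Left-handed substrate in the green flask reads 0 % at 20.0 min, so I expect you to find the flask at rest when you come, and you need not touch it. I take the last side product reading, 87 %, and the ratio turns it into 8.75 % of left-handed product.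

The forecast says that at 3.0 h all of the left-handed substrate has reacted, with conversion 100 %, left-handed product 10 % (range 8 % to 12 %) and side product 87 % (range 84.5 % to 89.5 %), since “no lasting equilibrium can hold substrate”. My product figure is lower than its value but inside its range.

In the flask at 3.0 h, all of the left-handed substrate has reacted, with conversion 100 %, left-handed product 7.86 % and side product 87.5 %.

    coupling partner + left-handed substrate → left-handed product (k = 0.00450 /M/s)
    coupling partner + right-handed substrate → right-handed product (k = 1.30 × 10⁻⁴ /M/s)
    left-handed substrate ⇌ achiral form (K = 1.60, k = 0.130 /s)
    right-handed substrate ⇌ achiral form (K = 1.60, k = 0.130 /s)
    achiral form → waste (k = 8.00 × 10⁻⁴ /s)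
    achiral form → side product (k = 0.0160 /s)
    2 coupling partner → self-condensation product (k = 0.00930 /M/s)

Left-handed product already stands at 7.84 % after 0.150 h, and a run ten times as long changes it by nothing. The ratio, a reading with its scatter, put on this side product gives 8.84 %.

For a neighbour flask with 0.750 equiv of coupling partner, a quarter of the charge in the green flask, I scale the ratio in proportion to 0.0251. That flask gives 3.35 % of left-handed product and 92.0 % of side product, a ratio of 0.0364, higher than the scaled one.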